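The C5 methyl (C14) and the C10 hydrogen are read as the two ends of a broken cyclopropane bond. C14 starts as a CH2 bridge across the C5–C10 ring fusion. It is released later, when the ring-B enol (C8=C9) pushes C10–C14 open. The feature exploited is that C8–O lies para to C5 in ring B while C3/C4 of ring A adjoin C5, which is the pattern of 6-methoxy-1-tetralone. In one operation the key step forms C5–C14 and C10–C14, closes the three-membered ring and fixes both fusion carbons on the β face. Its precursor is the Birch-derived 3β-hydroxy-4α-methyl-5(10)-octalin with C8 masked as an ethylene ketal.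

Key step: step 5

**Conventions.** Eremophilane numbering is used: ring A = C1–C5, C10; ring B = C5–C10; C14 on C5; C15 on C4. β is the face of C14. Read from the SMILES, the target is 3α-O-angelate, 4β-Me, 5β-Me, 7β-isopropenyl, 9β-O-senecioate, 10β-H (3R,4R,5R,7R,9R,10S). It is a cis-decalin whose favoured double chair has C14 axial on ring A and every other substituent equatorial.

**Design points.**
- (a) C8 stays a ketal from step 4 to step 8. A free β,γ-unsaturated ketone with a doubly activated C9–H would otherwise meet zinc alkoxides and zinc iodide in the key step. The ketal is also needed for (b).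
- (b) In 8, C3 and C4 have the opposite sense to the target and only steer C14. They are corrected on the propellane (steps 6 and 7), before the cyclopropane is opened. Three problems would arise after opening:
  - The 9-ene-3,8-dione should show almost no energy difference between the C4 epimers. C10 is sp2, so an axial 4α-methyl has lost a 1,3-diaxial partner, while the equatorial 4β-methyl is gauche to both C14 and C6.
  - The axial C14 methyl would block the axial hydride path at C3. Hydrides would then give the axial alcohol, as with friedelane-type 3-ketones.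
  - The enone would not survive a dissolving metal.
- (c) While C3 is a ketone (12, 13), the ring could also be opened from the ring-A side (C5–C14). These two compounds therefore see no acid.

**Assumption.** The sense of induction of IpcBH2 is taken from 1-methyl- and 1-phenylcycloalkenes. Should alkene 4 respond in the opposite sense, the reagent from (−)-α-pinene is used and nothing else changes.

Step 1
Reactants: 1 6-methoxy-1-tetralone; 2 methylmagnesium bromide
Product: 4 7-methoxy-4-methyl-1,2-dihydronaphthalene, via tertiary benzylic alcohol 3 (not isolated)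
Conditions: MeMgBr, THF, 0 °C to rt; then 2 M HCl, rt
Reagents that add atoms: methylmagnesium bromide, C[Mg]Br
Why: Grignard 1,2-addition brings in C15, and E1 dehydration of the p-methoxybenzylic tertiary alcohol gives the conjugated endocyclic C3=C4 alkene; no stereocentre is formed.

Step 2
Reactants: 4 7-methoxy-4-methyl-1,2-dihydronaphthalene
Product: 6 (1S,2S)-6-methoxy-1-methyl-1,2,3,4-tetrahydronaphthalen-2-ol, via isopinocampheyl(tetralinyl)borane 5 (not isolated)
Conditions: IpcBH2 [made beforehand from (+)-α-pinene], Et2O, −25 °C; then NaOH, 30% H2O2, 0 °C to rt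
Reagents that add atoms: hydrogen peroxide, OO
Why: In this Brown asymmetric hydroboration–oxidation boron goes to the less substituted, non-benzylic C3 (helped by the para methoxy group), syn addition of H and B makes 3-OH and 4-CH3 trans, the chiral borane selects the face (3β-O, 4β-H, hence 4α-CH3), oxidation proceeds with retention, and alcohol 6 can be recrystallised to raise its optical purity.

Step 3
Reactants: 6 (1S,2S)-6-methoxy-1-methyl-1,2,3,4-tetrahydronaphthalen-2-ol
Product: 7 (1S,2S)-6-methoxy-1-methyl-1,2,3,4,5,8-hexahydronaphthalen-2-ol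
Conditions: Li, NH3(l), THF, t-BuOH, −78 to −33 °C; NH4Cl
Reagents that add atoms: none
Why: Birch reduction of the anisole ring protonates ortho and meta to the methoxy group, which leaves the C7=C8 enol ether and the tetrasubstituted C5=C10 alkene unconjugated, while the C3 alkoxide and the C3/C4 centres are spectators.

Step 4
Reactants: 7 (1S,2S)-6-methoxy-1-methyl-1,2,3,4,5,8-hexahydronaphthalen-2-ol
Product: 8 8,8-ethylenedioxy-4α-methyl-5(10)-octalin-3β-ol
Conditions: ethylene glycol, PPTS (cat.), THF, rt
Reagents that add atoms: ethylene glycol, OCCO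
Why: Acid-catalysed addition of the diol to the enol ether (protonation at C7, oxocarbenium ion at C8, transketalisation) gives the ketal without ever freeing the β,γ-unsaturated ketone, so C5=C10 cannot move into conjugation and no stereocentre changes.

Step 5
Reactants: 8 8,8-ethylenedioxy-4α-methyl-5(10)-octalin-3β-ol; 9 diiodomethane
Product: 11 8,8-ethylenedioxy-4α-methyl-5β,10β-methanodecalin-3β-ol, via iodomethylzinc alkoxide 10 (not isolated)
Conditions: Et2Zn (3 equiv), CH2I2 (3 equiv), CH2Cl2, −15 °C to rt; aq NH4Cl
Reagents that add atoms: diiodomethane, ICI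
Why: Diethylzinc turns the C3 hydroxyl into a zinc alkoxide and exchange with CH2I2 gives the bound carbenoid 10, which, activated by a second zinc species, hands its CH2 to the C5=C10 π bond through the concerted butterfly transition state, so C5–C14 and C10–C14 form together and syn. The closest known reaction type is the Simmons–Smith reaction (Furukawa variant) of Birch-derived tetrasubstituted 5(10)-alkenes under the direction of a homoallylic hydroxyl. The three-membered ring closes by [2+1] methylene transfer to the alkene, not by cyclisation of a chain, and turns the octalin into a [4.4.1]propellane. C5 and C10 are set in the same event: their mutual cis relation follows from the concerted addition, and their β sense from the 3β-oxygen that carries the zinc. The step needs β-face selectivity, and allylic strain against C6H2 keeps the 4α-methyl pseudoaxial, which places the trans 3β-alkoxide axial above C5 and the methyl across the α face, so director and shield act in the same sense. Chemoselectivity is settled beforehand, because the enol ether bond of 7 has become a ketal and no enolisable β,γ-unsaturated ketone is exposed to zinc iodide.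

Step 6
Reactants: 11 8,8-ethylenedioxy-4α-methyl-5β,10β-methanodecalin-3β-ol
Product: 13 8,8-ethylenedioxy-4β-methyl-5β,10β-methanodecalin-3-one, via 4α-methyl ketone 12 (not isolated)
Conditions: TPAP (cat.), NMO, 4 Å MS, CH2Cl2, rt; filter, then NaOMe (cat.), MeOH, rt
Reagents that add atoms: none
Why: The neutral Ley–Griffith oxidation spares ketal and cyclopropane, and base-catalysed enolate equilibration should then move C15 to the β face, because the cyclopropane bends the C5–C6 bond toward the α face, where it nearly eclipses a 4α-methyl, and leaves the widest gap (between C14 and C6) for a pseudoequatorial 4β-methyl.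

Step 7
Reactants: 13 8,8-ethylenedioxy-4β-methyl-5β,10β-methanodecalin-3-one
Product: 14 8,8-ethylenedioxy-4β-methyl-5β,10β-methanodecalin-3α-ol
Conditions: Li, NH3(l), THF, EtOH, −78 °C; NH4Cl
Reagents that add atoms: none
Why: Dissolving-metal reduction of the ketone runs through the ketyl and gives the more stable alcohol, here the equatorial 3α-OH trans to the 4β-methyl, while the ketal and the non-conjugated cyclopropane are inert to the metal.

Step 8
Reactants: 14 8,8-ethylenedioxy-4β-methyl-5β,10β-methanodecalin-3α-ol
Product: 16 (4aR,5R,6R)-6-hydroxy-4a,5-dimethyl-4,4a,5,6,7,8-hexahydronaphthalen-2(3H)-one, via cyclopropyl ketone 15 (not isolated)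
Conditions: 3 M HCl, THF–MeOH, 60 °C
Reagents that add atoms: water, O
Why: Acid first hydrolyses the ketal and then cleaves the β-cyclopropyl ketone by homoconjugate protonolysis, in which the C8 enol donates through C9 into C10 while C14 takes the proton; the external C10–C14 bond is aligned with the enol π orbital whereas C5–C10 lies in the ring plane, so C14 becomes the 5β-methyl with C5 untouched, the 9-en-8-one appears, and no ring-A enol can compete because C3 is now an alcohol.

Step 9
Reactants: 16 3α-hydroxy-4β,5β-dimethyl-9-octalin-8-one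
Product: 17 3α-(tert-butyldimethylsilyloxy)-4β,5β-dimethyl-9-octalin-8-one
Conditions: TBSCl, imidazole, DMF, rt
Reagents that add atoms: tert-butyldimethylsilyl chloride, CC(C)(C)[Si](C)(C)Cl
Why: Imidazole-promoted silyl ether formation protects the equatorial C3 hydroxyl with a group that withstands silane, peracid and amide base, and the chloride (unlike the triflate) leaves the enone alone.

Step 10
Reactants: 17 3α-(tert-butyldimethylsilyloxy)-4β,5β-dimethyl-9-octalin-8-one
Product: 18 cis-fused 10βH C8=C9 dimethylphenylsilyl enol ether of the 3α-OTBS decalone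
Conditions: [(Ph3P)CuH]6 (cat.), PhMe2SiH, toluene, rt
Reagents that add atoms: dimethylphenylsilane, C[SiH](C)c1ccccc1
Why: In this copper hydride 1,4-hydrosilylation (Stryker-type catalyst) the bulky Cu–H adds to C10 from the β face, because the α-axial path is closed by the axial hydrogens on C2, C4 and C6 (the same sense as cuprate additions to angular-methyl octalones), which sets 10β-H (cis fusion) and stores the enolate regiospecifically as the C8=C9 silyl enol ether.

Step 11
Reactants: 18 cis-fused C8=C9 dimethylphenylsilyl enol ether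
Product: 21 9β-hydroxy-3α-(tert-butyldimethylsilyloxy)-4β,5β-dimethyl-10βH-decalin-8-one, via silyloxy epoxide 19 (not isolated), via 9β-silyloxy ketone 20 (not isolated)
Conditions: mCPBA, NaHCO3, CH2Cl2, −20 °C; then 10% aq citric acid, THF, rt
Reagents that add atoms: 3-chloroperbenzoic acid, OOC(=O)c1cccc(Cl)c1
Why: In the Rubottom oxidation the peracid epoxidises the electron-rich C8=C9 bond from the convex β face, since the equatorial 3α/4β groups lock the conformer in which C4 and its axial hydrogen cover the α face of ring B, and silyl migration followed by mild hydrolysis gives the 9β (equatorial) alcohol, which is also the more stable epimer.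

Step 12
Reactants: 21 9β-hydroxy ketone
Product: 22 9β-(triethylsilyloxy)-3α-(tert-butyldimethylsilyloxy)-4β,5β-dimethyl-10βH-decalin-8-one
Conditions: TESCl, imidazole, CH2Cl2, 0 °C to rt
Reagents that add atoms: triethylsilyl chloride, CC[Si](Cl)(CC)CC
Why: Silyl ether formation masks the α-ketol (no enediolate or ketol shift under base) with a group that can later be removed in the presence of the C3 TBS ether.

Step 13
Reactants: 22 9β-OTES ketone; 23 2-bromopropene
Product: 26 7β-isopropenyl-9β-(triethylsilyloxy)-3α-(tert-butyldimethylsilyloxy)-4β,5β-dimethyl-10βH-decalin-8-one, via lithium enolate 24 (not isolated), via lithium dienolate 25 (not isolated)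
Conditions: LiHMDS (2.2 equiv), THF, −78 °C; Pd2(dba)3 (cat.), t-Bu3P·HBF4 (cat.), 2-bromopropene, −78 °C to rt; AcOH, −78 °C; Et3N, CH2Cl2, rt if the 7α epimer is present
Reagents that add atoms: 2-bromopropene, C=C(C)Br
Why: In this palladium-catalysed α-alkenylation of a ketone enolate, kinetic deprotonation takes the unhindered C7–H rather than the tertiary, silyloxy-bearing C9–H, the more acidic product rests as dienolate 25 (which prevents a second coupling), cold acid protonates its α carbon to keep the double bond out of conjugation, and C7 ends β (equatorial) because a 7α group would be 1,3-diaxial to C4.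

Step 14
Reactants: 26 7β-isopropenyl bis-silyl ether
Product: 27 9β-hydroxy-7β-isopropenyl-3α-(tert-butyldimethylsilyloxy)-4β,5β-dimethyl-10βH-decalin-8-one
Conditions: AcOH–THF–H2O, rt
Reagents that add atoms: none
Why: In this selective acidic solvolysis of silyl ethers the triethylsilyl group leaves much faster than the hindered TBS group, and the weak acid should leave the β,γ-unsaturated ketone and C7/C9 unchanged.

Step 15
Reactants: 27 9β-hydroxy ketone; 28 3-methylbut-2-enoyl chloride (senecioyl chloride)
Product: 29 9β-senecioyloxy-7β-isopropenyl-3α-(tert-butyldimethylsilyloxy)-4β,5β-dimethyl-10βH-decalin-8-one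
Conditions: senecioyl chloride, pyridine, DMAP (cat.), CH2Cl2, 0 °C
Reagents that add atoms: 3-methylbut-2-enoyl chloride, CC(C)=CC(=O)Cl
Why: DMAP-catalysed acylation of the α-ketol is run with pyridine rather than a trialkylamine to keep vinylketene formation, and thus deconjugation of the acyl unit, low, and C9 keeps its equatorial configuration.

Step 16
Reactants: 29 9β-senecioate TBS ether
Product: 30 3α-hydroxy-9β-senecioyloxy-7β-isopropenyl-4β,5β-dimethyl-10βH-decalin-8-one
Conditions: HF·pyridine, pyridine, THF, 0 °C to rt
Reagents that add atoms: none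
Why: Fluoride-mediated desilylation in a buffered, non-basic medium leaves the ester, the isopropenyl ketone and the epimerisable C7 and C9 centres alone.

Step 17
Reactants: 30 3α-hydroxy 9β-senecioate; 31 angelic acid
Product: 33 target (CNP0375730.2), via mixed anhydride 32 (not isolated)
Conditions: angelic acid, 2,4,6-trichlorobenzoyl chloride, Et3N, toluene, rt; then 30, toluene, 75 °C
Reagents that add atoms: angelic acid, C/C=C(/C)C(=O)O
Why: In this Yamaguchi-type esterification the alcohol attacks the less hindered angeloyl carbonyl of 32, C3–O is not broken so the 3α configuration is kept, and running without a nucleophilic catalyst or strong base should preserve the Z geometry and the unconjugated isopropenyl ketone.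

Compound list
1 | 6-methoxy-1-tetralone | COc1ccc2c(c1)CCCC2=O | starting material
2 | methylmagnesium bromide | C[Mg]Br | starting material
3 | 6-methoxy-1-methyl-1,2,3,4-tetrahydronaphthalen-1-ol (racemic) | COc1ccc2c(c1)CCCC2(C)O | intermediate
4 | 7-methoxy-4-methyl-1,2-dihydronaphthalene | COc1ccc2c(c1)CCC=C2C | intermediate
5 | isopinocampheyl[(1R,2S)-6-methoxy-1-methyltetralin-2-yl]borane | C[C@H]1[C@H](B[C@H]3CCc4cc(OC)ccc4[C@@H]3C)C[C@@H]2C[C@H]1C2(C)C | intermediate
6 | (1S,2S)-6-methoxy-1-methyl-1,2,3,4-tetrahydronaphthalen-2-ol (trans; 3β-OH, 4α-Me) | C[C@@H]1[C@@H](O)CCc2cc(OC)ccc12 | intermediate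
7 | (1S,2S)-6-methoxy-1-methyl-1,2,3,4,5,8-hexahydronaphthalen-2-ol | C[C@@H]1[C@@H](O)CCC2=C1CC=C(OC)C2 | intermediate
8 | 8,8-ethylenedioxy-4α-methyl-5(10)-octalin-3β-ol (key-step precursor) | C[C@@H]1[C@@H](O)CCC2=C1CCC3(OCCO3)C2 | intermediate
9 | diiodomethane | ICI | starting material
10 | iodomethylzinc 3β-alkoxide of 8 | C[C@@H]1[C@@H](O[Zn]CI)CCC2=C1CCC3(OCCO3)C2 | intermediate
11 | 8,8-ethylenedioxy-4α-methyl-5β,10β-methanodecalin-3β-ol (key-step product, [4.4.1]propellane) | C[C@@H]1[C@@H](O)CC[C@@]23C[C@@]12CCC4(OCCO4)C3 | intermediate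
12 | 8,8-ethylenedioxy-4α-methyl-5β,10β-methanodecalin-3-one | C[C@@H]1C(=O)CC[C@@]23C[C@@]12CCC4(OCCO4)C3 | intermediate
13 | 8,8-ethylenedioxy-4β-methyl-5β,10β-methanodecalin-3-one | C[C@H]1C(=O)CC[C@@]23C[C@@]12CCC4(OCCO4)C3 | intermediate
14 | 8,8-ethylenedioxy-4β-methyl-5β,10β-methanodecalin-3α-ol | C[C@H]1[C@H](O)CC[C@@]23C[C@@]12CCC4(OCCO4)C3 | intermediate
15 | 3α-hydroxy-4β-methyl-5β,10β-methanodecalin-8-one | C[C@H]1[C@H](O)CC[C@@]23C[C@@]12CCC(=O)C3 | intermediate
16 | (4aR,5R,6R)-6-hydroxy-4a,5-dimethyl-4,4a,5,6,7,8-hexahydronaphthalen-2(3H)-one (3α-OH, 4β,5β-Me2, 9-en-8-one) | C[C@H]1[C@H](O)CCC2=CC(=O)CC[C@]12C | intermediate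
17 | TBS ether of 16 | C[C@H]1[C@H](O[Si](C)(C)C(C)(C)C)CCC2=CC(=O)CC[C@]12C | intermediate
18 | cis-fused (10β-H) C8=C9 dimethylphenylsilyl enol ether, 3α-OTBS | C[C@H]1[C@H](O[Si](C)(C)C(C)(C)C)CC[C@@H]2C=C(O[Si](C)(C)c3ccccc3)CC[C@]12C | intermediate
19 | 8β,9β-epoxide of 18 | C[C@H]1[C@H](O[Si](C)(C)C(C)(C)C)CC[C@@H]2[C@H]3O[C@@]3(O[Si](C)(C)c4ccccc4)CC[C@]12C | intermediate
20 | 9β-(dimethylphenylsilyloxy)-3α-OTBS-4β,5β-dimethyl-10βH-decalin-8-one | C[C@H]1[C@H](O[Si](C)(C)C(C)(C)C)CC[C@@H]2[C@@H](O[Si](C)(C)c3ccccc3)C(=O)CC[C@]12C | intermediate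
21 | 9β-hydroxy-3α-OTBS-4β,5β-dimethyl-10βH-decalin-8-one | C[C@H]1[C@H](O[Si](C)(C)C(C)(C)C)CC[C@@H]2[C@@H](O)C(=O)CC[C@]12C | intermediate
22 | 9β-OTES-3α-OTBS-4β,5β-dimethyl-10βH-decalin-8-one | C[C@H]1[C@H](O[Si](C)(C)C(C)(C)C)CC[C@@H]2[C@@H](O[Si](CC)(CC)CC)C(=O)CC[C@]12C | intermediate
23 | 2-bromopropene | C=C(C)Br | starting material
24 | lithium C7=C8 enolate of 22 | C[C@H]1[C@H](O[Si](C)(C)C(C)(C)C)CC[C@@H]2[C@@H](O[Si](CC)(CC)CC)C(O[Li])=CC[C@]12C | intermediate
25 | lithium dienolate of 26 | C[C@H]1[C@H](O[Si](C)(C)C(C)(C)C)CC[C@@H]2[C@@H](O[Si](CC)(CC)CC)C(O[Li])=C(C(C)=C)C[C@]12C | intermediate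
26 | 7β-isopropenyl-9β-OTES-3α-OTBS-4β,5β-dimethyl-10βH-decalin-8-one | C[C@H]1[C@H](O[Si](C)(C)C(C)(C)C)CC[C@@H]2[C@@H](O[Si](CC)(CC)CC)C(=O)[C@@H](C(C)=C)C[C@]12C | intermediate
27 | 9β-hydroxy-7β-isopropenyl-3α-OTBS-4β,5β-dimethyl-10βH-decalin-8-one | C[C@H]1[C@H](O[Si](C)(C)C(C)(C)C)CC[C@@H]2[C@@H](O)C(=O)[C@@H](C(C)=C)C[C@]12C | intermediate
28 | 3-methylbut-2-enoyl chloride (senecioyl chloride) | CC(C)=CC(=O)Cl | starting material
29 | 9β-senecioyloxy-7β-isopropenyl-3α-OTBS-4β,5β-dimethyl-10βH-decalin-8-one | C[C@H]1[C@H](O[Si](C)(C)C(C)(C)C)CC[C@@H]2[C@@H](OC(=O)C=C(C)C)C(=O)[C@@H](C(C)=C)C[C@]12C | intermediate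
30 | 3α-hydroxy-9β-senecioyloxy-7β-isopropenyl-4β,5β-dimethyl-10βH-decalin-8-one | C[C@H]1[C@H](O)CC[C@@H]2[C@@H](OC(=O)C=C(C)C)C(=O)[C@@H](C(C)=C)C[C@]12C | intermediate
31 | angelic acid, (Z)-2-methylbut-2-enoic acid | C/C=C(/C)C(=O)O | starting material
32 | angelic 2,4,6-trichlorobenzoic anhydride | C/C=C(/C)C(=O)OC(=O)c1c(Cl)cc(Cl)cc1Cl | intermediate
33 | 3α-angeloyloxy-9β-senecioyloxy-10βH-eremophil-11-en-8-one (CNP0375730.2) | C=C(C)[C@H]1C[C@@]2(C)[C@H](CC[C@@H](OC(=O)/C(C)=C\C)[C@@H]2C)[C@@H](OC(=O)C=C(C)C)C1=O | target

Total step count: 17. Longest linear sequence: 17 steps (1 to 33).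

Steps most likely to fail

**Step 13 (α-alkenylation at C7).**
- Proton exchange between enolates may move the enolate toward C9.
- The dienolate may be reprotonated at the terminal carbon, so that the double bond drifts into conjugation, or on the wrong face of C7.
- Palladium hydride pathways may consume the bromide.

The fallback replaces the cross-coupling by carbonyl addition. It sets out from 22. The zinc enolate (LDA, then ZnCl2, THF, −78 °C) is added to acetone to give the 7β-(2-hydroxypropan-2-yl) ketone F1. Mesylation (MsCl, Et3N, DMAP) gives the tertiary mesylate F2. This eliminates by E1cB in the same flask to the conjugated 7(11)-ene, the isopropylidene ketone F3. The extended potassium dienolate is then formed (KOt-Bu, THF/t-BuOH) and quenched inversely into cold aqueous acetic acid. This protonates C7 kinetically and returns to the route at 26.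

**Step 6 (oxidation and C4 equilibration).**
- The equilibrium may not lie far enough on the 4β side.
- Enolisation toward the crowded C4 may be slow.
- Long exposure to base may let the enolate open C5–C14.

The fallback sets C4 before the key step instead of after it, and sets out from 6. Ley–Griffith oxidation gives 6-methoxy-1-methyl-2-tetralone F4, whose benzylic centre racemises freely. Noyori-type asymmetric transfer hydrogenation under dynamic kinetic resolution follows (the Ru–TsDPEN enantiomer that gives the 2S carbinol, HCO2H/Et3N). It adds hydride anti to the pseudoaxial methyl and gives the cis alcohol F5 (3β-OH, 4β-Me). Birch reduction gives the dienol ether F6, and ketal exchange gives the ene ketal F7. The hydroxyl-directed Simmons–Smith reaction gives the propellane alcohol F8; here the oxygen alone has to outweigh the methyl group on the same face. Ley–Griffith oxidation of F8 returns to the route at 13.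

**Step 5 (key step).**
- The ketal oxygens may compete with the C3 alkoxide for zinc and erode the facial selectivity.
- Zinc iodide may strip the ketal.
- The hydroxyl may be O-methylated during a slow attack on the hindered alkene.

The fallback changes the protecting-group order and sets out from 7. Oxalic acid in aqueous methanol–THF hydrolyses only the enol ether, giving the free 3β-hydroxy-4α-methyl-5(10)-octalin-8-one F9. The same directed cyclopropanation, now with the C3 alkoxide as the only strong donor, gives the 5β,10β-methano ketone F10. Aprotic Noyori ketalisation (1,2-bis(trimethylsilyloxy)ethane, TMSOTf cat., CH2Cl2, −78 °C, then mild aqueous work-up) returns to the route at 11.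

Further compounds
F1 | step 13 | 7β-(2-hydroxypropan-2-yl)-9β-OTES-3α-OTBS-4β,5β-dimethyl-10βH-decalin-8-one | C[C@H]1[C@H](O[Si](C)(C)C(C)(C)C)CC[C@@H]2[C@@H](O[Si](CC)(CC)CC)C(=O)[C@@H](C(C)(C)O)C[C@]12C
F2 | step 13 | tertiary mesylate of F1 | C[C@H]1[C@H](O[Si](C)(C)C(C)(C)C)CC[C@@H]2[C@@H](O[Si](CC)(CC)CC)C(=O)[C@@H](C(C)(C)OS(C)(=O)=O)C[C@]12C
F3 | step 13 | 7-isopropylidene-9β-OTES-3α-OTBS-4β,5β-dimethyl-10βH-decalin-8-one | C[C@H]1[C@H](O[Si](C)(C)C(C)(C)C)CC[C@@H]2[C@@H](O[Si](CC)(CC)CC)C(=O)C(=C(C)C)C[C@]12C
F4 | step 6 | 6-methoxy-1-methyl-3,4-dihydronaphthalen-2(1H)-one (configurationally labile) | CC1C(=O)CCc2cc(OC)ccc12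
F5 | step 6 | (1R,2S)-6-methoxy-1-methyl-1,2,3,4-tetrahydronaphthalen-2-ol (cis; 3β-OH, 4β-Me) | C[C@H]1[C@@H](O)CCc2cc(OC)ccc12
F6 | step 6 | (1R,2S)-6-methoxy-1-methyl-1,2,3,4,5,8-hexahydronaphthalen-2-ol | C[C@H]1[C@@H](O)CCC2=C1CC=C(OC)C2
F7 | step 6 | 8,8-ethylenedioxy-4β-methyl-5(10)-octalin-3β-ol | C[C@H]1[C@@H](O)CCC2=C1CCC3(OCCO3)C2
F8 | step 6 | 8,8-ethylenedioxy-4β-methyl-5β,10β-methanodecalin-3β-ol | C[C@H]1[C@@H](O)CC[C@@]23C[C@@]12CCC4(OCCO4)C3
F9 | step 5 | 3β-hydroxy-4α-methyl-5(10)-octalin-8-one | C[C@@H]1[C@@H](O)CCC2=C1CCC(=O)C2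
F10 | step 5 | 3β-hydroxy-4α-methyl-5β,10β-methanodecalin-8-one | C[C@@H]1[C@@H](O)CC[C@@]23C[C@@]12CCC(=O)C3
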